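The synthesis rests on cutting the C3–C4 bond of the lactone ring (the lignan 8–8′ bond) instead of the exocyclic benzyl bonds or the C3–OH bond. The ring atoms C2(=O)–C3(O)–C4–C5 are read as a masked 2-alkoxypent-4-enoic acid. One Ireland–Claisen rearrangement therefore joins the two C6–C3 halves and sets the C3 tertiary carbinol and the C4 methine together. The precursor is a simple ester of O-benzylated danshensu and an (S,Z)-allylic alcohol. Chelated enolate geometry, Z-alkene geometry and 1,3-chirality transfer from one purchased carbinol centre decide both centres in a single chair. Alkene cleavage with lactonisation and one hydrogenolysis finish the synthesis.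

Key step: step 6

Remark on the chemistry: the carbinol centre of the danshensu-derived compounds is drawn as in the natural (R) acid. It is erased by enolisation in the key step, so partial racemisation on the way, or use of racemic material, has no consequence.

Step 1
Reactants: 1 sodium danshensu, sodium (R)-3-(3,4-dihydroxyphenyl)-2-hydroxypropanoate
Product: 2 benzyl (R)-2-(benzyloxy)-3-[3,4-bis(benzyloxy)phenyl]propanoate
Conditions: NaH (3.3 equiv), BnBr (4.5 equiv), TBAI (cat.), DMF, 0 °C to rt, N2
Reagents that add atoms: benzyl bromide, BrCc1ccccc1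
Why: Fourfold SN2 benzylation (Williamson ether synthesis at both phenoxides and the secondary alkoxide, O-alkylation of the carboxylate) masks every acidic site with one hydrogenolysable group, and no stereocentre is created.

Step 2
Reactants: 2 benzyl (R)-2-(benzyloxy)-3-[3,4-bis(benzyloxy)phenyl]propanoate
Product: 3 (R)-2-(benzyloxy)-3-[3,4-bis(benzyloxy)phenyl]propanoic acid
Conditions: LiOH, THF/MeOH/H2O, rt; then 1 M HCl
Reagents that add atoms: lithium hydroxide, [Li+].[OH-]
Why: Saponification (BAc2 ester hydrolysis) cleaves only the benzyl ester because alkyl and aryl benzyl ethers are inert to hydroxide.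

Step 3
Reactants: 4 (S)-but-3-yn-2-ol; 5 3,4-dimethoxybenzyl bromide
Product: 7 (S)-5-(3,4-dimethoxyphenyl)pent-3-yn-2-ol, via bis(bromomagnesium) alkoxide acetylide 6 (not isolated)
Conditions: EtMgBr (2.1 equiv), THF, 0 °C to rt; CuBr·SMe2 (10 mol %), then 5, 45 °C; aq NH4Cl
Reagents that add atoms: ethylmagnesium bromide, CC[Mg]Br (Mg and Br are held only in intermediate 6)
Why: Copper(I)-catalysed alkylation of an alkynyl Grignard reagent with a reactive benzylic bromide forms the sp–sp3 bond, the magnesium alkoxide being too weak a nucleophile to compete, and the carbinol centre bought with 4 is not touched.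

Step 4
Reactants: 7 (S)-5-(3,4-dimethoxyphenyl)pent-3-yn-2-ol
Product: 8 (2S,3Z)-5-(3,4-dimethoxyphenyl)pent-3-en-2-ol
Conditions: H2 (1 atm), Lindlar catalyst, quinoline, EtOAc, rt
Reagents that add atoms: none
Why: Lindlar semihydrogenation delivers both hydrogens syn on the poisoned palladium surface, which should give the Z-alkene and stop there, with the aryl ethers and the carbinol centre unaffected.

Step 5
Reactants: 3 (R)-2-(benzyloxy)-3-[3,4-bis(benzyloxy)phenyl]propanoic acid; 8 (2S,3Z)-5-(3,4-dimethoxyphenyl)pent-3-en-2-ol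
Product: 9 (2S,3Z)-5-(3,4-dimethoxyphenyl)pent-3-en-2-yl (2R)-2-(benzyloxy)-3-[3,4-bis(benzyloxy)phenyl]propanoate
Conditions: EDC·HCl, DMAP (cat.), CH2Cl2, 0 °C to rt
Reagents that add atoms: none
Why: Steglich esterification acylates the oxygen of 8 without breaking its C–O bond, so the (S) centre and the Z-alkene are carried unchanged into 9.

Step 6
Reactants: 9 (2S,3Z)-5-(3,4-dimethoxyphenyl)pent-3-en-2-yl (2R)-2-(benzyloxy)-3-[3,4-bis(benzyloxy)phenyl]propanoate
Product: 13 (2S,3S,4E)-2-(benzyloxy)-2-[3,4-bis(benzyloxy)benzyl]-3-(3,4-dimethoxybenzyl)hex-4-enoic acid, via chelated lithium enolate 10 (not isolated), via (Z)-silyl ketene acetal 11 (not isolated), via trimethylsilyl ester 12 (not isolated)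
Conditions: LDA (1.2 equiv), THF, −78 °C; TMSCl, −78 °C to rt, then 45 °C; 1 M HCl work-up
Reagents that add atoms: lithium diisopropylamide, [Li]N(C(C)C)C(C)C (Li is held only in 10); chlorotrimethylsilane, C[Si](C)(C)Cl (Me3Si is held only in 11 and 12)
Why: LDA removes the C2–H of 9 and lithium is held in a five-membered chelate between the enolate oxygen and the benzyloxy oxygen, so O-silylation gives the (Z)-silyl ketene acetal 11 (OSiMe3 cis to OBn), which on warming undergoes a concerted suprafacial [3,3]-sigmatropic shift (Ireland–Claisen rearrangement, the closest known type being that of allylic esters of O-protected glycolic and lactic acids) that breaks the allylic C–O bond and makes the future C3–C4 bond. No ring is closed; the only cyclic array is the six-membered chair transition state, and the lactone ring is closed in step 7. In that chair OBn is equatorial and the bis(benzyloxy)benzyl group axial on the ketene acetal terminus, while the Z-alkene forces the dimethoxybenzyl group axial on the other terminus, so the two arylmethyl groups are antiperiplanar across the new bond, which becomes trans benzyl groups and an oxygen cis to the C4 benzyl group in the lactone, the relative configuration of the target. The absolute sense comes from the (S)-carbinol centre: the chair with its methyl group equatorial brings C2 to the alkene face syn to the departing C–O bond and gives (2S,3S)-13 with an (E)-propenyl group, whereas the other chair needs an axial methyl group in a 1,3-diaxial (A1,3) clash with the Z-substituent. The step needs control of enolate geometry (secured by the chelating α-benzyloxy group and lithium in THF), chair over boat (acyclic ester, with the two largest groups anti only in the chair) and deprotonation at C2 and not at the allylic-benzylic CH2 (secured by the far higher acidity of the ester α-CH at −78 °C). The C2 centre of 9 is erased on enolisation, so its configuration and purity do not matter.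

Step 7
Reactants: 13 (2S,3S,4E)-2-(benzyloxy)-2-[3,4-bis(benzyloxy)benzyl]-3-(3,4-dimethoxybenzyl)hex-4-enoic acid
Product: 16 (3S,4S)-3-(benzyloxy)-3-[3,4-bis(benzyloxy)benzyl]-4-(3,4-dimethoxybenzyl)dihydrofuran-2(3H)-one, via 4-oxo acid 14 (not isolated), via 4-hydroxy acid 15 (not isolated)
Conditions: O3, CH2Cl2/MeOH, −78 °C (Sudan Red 7B end point); NaBH4, −78 to 0 °C; 1 M HCl, rt
Reagents that add atoms: ozone, [O-][O+]=O
Why: Ozonolysis with reductive borohydride work-up cuts the only alkene to the C5 aldehyde and reduces it cold before C4 can epimerise, and acid then closes the ring by 5-exo-trig lactonisation helped by the fully substituted C3, no bond at either stereocentre being changed.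

Step 8
Reactants: 16 (3S,4S)-3-(benzyloxy)-3-[3,4-bis(benzyloxy)benzyl]-4-(3,4-dimethoxybenzyl)dihydrofuran-2(3H)-one
Product: 17 (3S,4S)-3-(3,4-dihydroxybenzyl)-4-(3,4-dimethoxybenzyl)-3-hydroxydihydrofuran-2(3H)-one (CNP0142775.1)
Conditions: H2 (1 atm), Pd(OH)2/C, EtOAc/EtOH, rt
Reagents that add atoms: none
Why: Catalytic hydrogenolysis cleaves the three O–CH2Ph bonds (two aryl benzyl ethers, one tertiary alkyl benzyl ether) while the methyl ethers, the lactone and the non-benzylic C3–O bond are inert, and no epimerisable centre is present.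

Compound list
1 | sodium danshensu, sodium (R)-3-(3,4-dihydroxyphenyl)-2-hydroxypropanoate | [Na+].[O-]C(=O)[C@H](O)Cc1ccc(O)c(O)c1 | starting material
2 | benzyl (R)-2-(benzyloxy)-3-[3,4-bis(benzyloxy)phenyl]propanoate | O=C(OCc1ccccc1)[C@H](OCc1ccccc1)Cc1ccc(OCc2ccccc2)c(OCc2ccccc2)c1 | intermediate
3 | (R)-2-(benzyloxy)-3-[3,4-bis(benzyloxy)phenyl]propanoic acid | OC(=O)[C@H](OCc1ccccc1)Cc1ccc(OCc2ccccc2)c(OCc2ccccc2)c1 | intermediate
4 | (S)-but-3-yn-2-ol | C[C@H](O)C#C | starting material
5 | 3,4-dimethoxybenzyl bromide | COc1ccc(CBr)cc1OC | starting material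
6 | bis(bromomagnesium) salt of 4 (O–MgBr and alkynyl C–MgBr) | C[C@H](O[Mg]Br)C#C[Mg]Br | intermediate
7 | (S)-5-(3,4-dimethoxyphenyl)pent-3-yn-2-ol | C[C@H](O)C#CCc1ccc(OC)c(OC)c1 | intermediate
8 | (2S,3Z)-5-(3,4-dimethoxyphenyl)pent-3-en-2-ol | C[C@H](O)/C=C\Cc1ccc(OC)c(OC)c1 | intermediate
9 | (2S,3Z)-5-(3,4-dimethoxyphenyl)pent-3-en-2-yl (2R)-2-(benzyloxy)-3-[3,4-bis(benzyloxy)phenyl]propanoate | C[C@H](OC(=O)[C@H](OCc1ccccc1)Cc1ccc(OCc2ccccc2)c(OCc2ccccc2)c1)/C=C\Cc1ccc(OC)c(OC)c1 | intermediate
10 | chelated lithium enolate of 9 (OLi cis to OBn) | [Li]O/C(O[C@@H](C)/C=C\Cc1ccc(OC)c(OC)c1)=C(\OCc1ccccc1)Cc1ccc(OCc2ccccc2)c(OCc2ccccc2)c1 | intermediate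
11 | (Z)-trimethylsilyl ketene acetal of 9 (OSiMe3 cis to OBn) | C[Si](C)(C)O/C(O[C@@H](C)/C=C\Cc1ccc(OC)c(OC)c1)=C(\OCc1ccccc1)Cc1ccc(OCc2ccccc2)c(OCc2ccccc2)c1 | intermediate
12 | trimethylsilyl (2S,3S,4E)-2-(benzyloxy)-2-[3,4-bis(benzyloxy)benzyl]-3-(3,4-dimethoxybenzyl)hex-4-enoate | C[Si](C)(C)OC(=O)[C@]([C@@H](Cc1ccc(OC)c(OC)c1)/C=C/C)(OCc1ccccc1)Cc1ccc(OCc2ccccc2)c(OCc2ccccc2)c1 | intermediate
13 | (2S,3S,4E)-2-(benzyloxy)-2-[3,4-bis(benzyloxy)benzyl]-3-(3,4-dimethoxybenzyl)hex-4-enoic acid | OC(=O)[C@]([C@@H](Cc1ccc(OC)c(OC)c1)/C=C/C)(OCc1ccccc1)Cc1ccc(OCc2ccccc2)c(OCc2ccccc2)c1 | intermediate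
14 | (2S,3R)-2-(benzyloxy)-2-[3,4-bis(benzyloxy)benzyl]-3-(3,4-dimethoxybenzyl)-4-oxobutanoic acid (same spatial arrangement as 13; the C3 descriptor changes by priority only) | OC(=O)[C@]([C@@H](Cc1ccc(OC)c(OC)c1)C=O)(OCc1ccccc1)Cc1ccc(OCc2ccccc2)c(OCc2ccccc2)c1 | intermediate
15 | (2S,3S)-2-(benzyloxy)-2-[3,4-bis(benzyloxy)benzyl]-3-(3,4-dimethoxybenzyl)-4-hydroxybutanoic acid | OC(=O)[C@]([C@@H](Cc1ccc(OC)c(OC)c1)CO)(OCc1ccccc1)Cc1ccc(OCc2ccccc2)c(OCc2ccccc2)c1 | intermediate
16 | (3S,4S)-3-(benzyloxy)-3-[3,4-bis(benzyloxy)benzyl]-4-(3,4-dimethoxybenzyl)dihydrofuran-2(3H)-one | COc1ccc(C[C@H]2COC(=O)[C@]2(OCc2ccccc2)Cc2ccc(OCc3ccccc3)c(OCc3ccccc3)c2)cc1OC | intermediate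
17 | (3S,4S)-3-(3,4-dihydroxybenzyl)-4-(3,4-dimethoxybenzyl)-3-hydroxydihydrofuran-2(3H)-one | COc1ccc(C[C@H]2COC(=O)[C@]2(O)Cc2ccc(O)c(O)c2)cc1OC | target

Total step count: 8. Longest linear sequence: 6 (steps 1, 2, 5, 6, 7, 8; the branch 3, 4, 5, 6, 7, 8 is equally long).

Steps most likely to fail

1. Step 6 (key step).
- Risk: incomplete chelation control when the fully substituted enolate forms, or leakage through a boat transition state, would erode the C3/C4 relative configuration. Slow O-silylation would let the enolate fragment on warming.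
- Fallback: it sets out from 8 and comes back at 16, and it sets the two centres one after the other instead of together.
- 8 is esterified with commercial benzyloxyacetic acid (EDC, DMAP) to (2S,3Z)-5-(3,4-dimethoxyphenyl)pent-3-en-2-yl (benzyloxy)acetate F1.
- The glycolate Ireland–Claisen rearrangement (LDA, TMSCl) has a less substituted chelated enolate, the best-behaved case. It should give (2S,3S,4E)-2-(benzyloxy)-3-(3,4-dimethoxybenzyl)hex-4-enoic acid F2, with C3 fixed by the same chirality transfer.
- Ozonolysis, NaBH4 and acid then give (3S,4S)-3-(benzyloxy)-4-(3,4-dimethoxybenzyl)dihydrofuran-2(3H)-one F3.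
- The lithium enolate of F3 is alkylated with 3,4-bis(benzyloxy)benzyl bromide F4 (from the commercial benzylic alcohol and PBr3). Attack occurs on the ring face anti to the C4 substituent and leads to 16.

2. Step 3.
- Risk: homocoupling of the electron-rich benzylic bromide, O-benzylation of the alkoxide, or propargyl-to-allene isomerisation of the skipped aryl alkyne would consume the material. Over-reduction in step 4 would add to the loss.
- Fallback: it sets out from 4 and 5 and comes back at 8, so steps 3 and 4 are both replaced. The Z-alkene is made first and the benzyl group is attached by sp2–sp3 cross-coupling.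
- 4 is iodinated at the alkyne terminus (NIS, cat. AgNO3, acetone) to (S)-4-iodobut-3-yn-2-ol F5.
- Diimide (2-nitrobenzenesulfonyl hydrazide, Et3N) reduces F5 by syn addition to (2S,3Z)-4-iodobut-3-en-2-ol F6.
- 5 is converted with zinc dust and LiCl in THF into 3,4-dimethoxybenzylzinc bromide F7.
- A Negishi coupling of F6 with excess F7 (Pd(OAc)2, SPhos, THF, rt) proceeds with retention of alkene geometry and gives 8.

3. Step 7.
- Risk: competing attack of ozone on the dialkoxyarene rings or on the benzyl ether CH2 groups, and epimerisation at C4 while the aldehyde is exposed.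
- Fallback: it sets out from 13 and comes back at 16. The alkene is cleaved with a metal-oxo oxidant that ignores arenes, in two flasks, and the aldehyde is isolated in a ring-closed form that cannot enolise.
- Lemieux–Johnson cleavage (cat. OsO4, NaIO4, 2,6-lutidine, dioxane/H2O) should give the pseudo-acid lactol (3S,4R)-3-(benzyloxy)-3-[3,4-bis(benzyloxy)benzyl]-4-(3,4-dimethoxybenzyl)-5-hydroxydihydrofuran-2(3H)-one F8 as a mixture at C5.
- NaBH4 in EtOH reduces F8 through its open form, and acidification closes the ring to 16.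

Further compounds
F1 | step 6 | (2S,3Z)-5-(3,4-dimethoxyphenyl)pent-3-en-2-yl (benzyloxy)acetate | C[C@H](OC(=O)COCc1ccccc1)/C=C\Cc1ccc(OC)c(OC)c1
F2 | step 6 | (2S,3S,4E)-2-(benzyloxy)-3-(3,4-dimethoxybenzyl)hex-4-enoic acid | OC(=O)[C@H]([C@@H](Cc1ccc(OC)c(OC)c1)/C=C/C)OCc1ccccc1
F3 | step 6 | (3S,4S)-3-(benzyloxy)-4-(3,4-dimethoxybenzyl)dihydrofuran-2(3H)-one | COc1ccc(C[C@H]2COC(=O)[C@H]2OCc2ccccc2)cc1OC
F4 | step 6 | 3,4-bis(benzyloxy)benzyl bromide | BrCc1ccc(OCc2ccccc2)c(OCc2ccccc2)c1
F5 | step 3 | (S)-4-iodobut-3-yn-2-ol | C[C@H](O)C#CI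
F6 | step 3 | (2S,3Z)-4-iodobut-3-en-2-ol | C[C@H](O)/C=C\I
F7 | step 3 | 3,4-dimethoxybenzylzinc bromide | COc1ccc(C[Zn]Br)cc1OC
F8 | step 7 | (3S,4R)-3-(benzyloxy)-3-[3,4-bis(benzyloxy)benzyl]-4-(3,4-dimethoxybenzyl)-5-hydroxydihydrofuran-2(3H)-one (mixture at C5) | COc1ccc(C[C@H]2C(O)OC(=O)[C@]2(OCc2ccccc2)Cc2ccc(OCc3ccccc3)c(OCc3ccccc3)c2)cc1OC
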